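**Plan**

- Retrosynthesis: the two O-benzyl groups go last. Ring A is then cut at C5'-C6' and C3'-C4', because its C6'(Me)-C1'(CO2Ar)-C2'(OMe)-C3'(Me) edge is the C6-C5-C4-C3 diene of a 4-methoxy-3,6-dimethyl-2-pyrone-5-carboxylate and its C4'(O)-C5'(Cl) edge is a chloroketene acetal.
- The pyrone is cut at O1-C2 and C4-C5 into the ring B aryl acetoacetate and methylmalonyl dichloride. The depside C-O bond is cut into the ring B phenol and acetylketene.
- Forward: ring B is completed from methyl atratate (C5 methyl via a formyl group, 2-O-benzyl via a temporary 4-O-silyl group). The hindered depside ester is made as an acetoacetate, the pyrone ring is annulated onto it, and ring A arises last from the pyrone by cycloaddition, loss of CO2 and loss of benzyl alcohol. One hydrogenolysis frees both phenols.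
- Stereochemistry: the target has no stereocentre. The stereocentres of the cycloadduct are transient and vanish on aromatisation.

Key step: step 12

Assumption: ArB denotes the ring B aryl group 3-(benzyloxy)-4-(methoxycarbonyl)-2,5,6-trimethylphenyl; ring B is numbered C1 (ester carbon) to C6 and ring A C1' (acyl carbon) to C6'; methylmalonyl dichloride is made in step 7 because its commercial supply is uncertain; the aldehyde oxygen introduced in step 1 is taken to come from the aqueous work-up.

**Route**

Step 1
Reactants: 1 methyl atratate (methyl 2,4-dihydroxy-3,6-dimethylbenzoate)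
Product: 3 methyl 5-formyl-2,4-dihydroxy-3,6-dimethylbenzoate, via chloro(methoxy)methyl arene 2 (not isolated)
Conditions: Cl2CHOMe, TiCl4, CH2Cl2, 0 °C to rt; then 1 M HCl (aq)
Reagents that add atoms: dichloromethyl methyl ether, COC(Cl)Cl; water, O
Why: Rieche formylation is an electrophilic aromatic substitution and C5 is the only free ring position, ortho to the 4-hydroxyl and para to the 2-hydroxyl, so one regioisomer is expected once the alpha-chloro ether is hydrolysed on work-up.

Step 2
Reactants: 3 methyl 5-formyl-2,4-dihydroxy-3,6-dimethylbenzoate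
Product: 5 methyl 2,4-dihydroxy-3,5,6-trimethylbenzoate, via hydroxymethyl arene 4 (not isolated)
Conditions: H2 (4 atm), 10% Pd/C, AcOH, 50 °C
Reagents that add atoms: none
Why: Catalytic hydrogenolysis of an ortho-hydroxy benzaldehyde over palladium in acetic acid runs through the benzylic alcohol, whose C-O bond is activated by the ortho and para oxygens, down to the methyl group, while the methyl ester and the arene are not reduced.

Step 3
Reactants: 5 methyl 2,4-dihydroxy-3,5,6-trimethylbenzoate
Product: 6 methyl 4-(tert-butyldimethylsilyloxy)-2-hydroxy-3,5,6-trimethylbenzoate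
Conditions: TBSCl, imidazole, DMF, rt
Reagents that add atoms: tert-butyldimethylsilyl chloride, CC(C)(C)[Si](C)(C)Cl
Why: Chemoselective O-silylation should occur only at the free 4-hydroxyl, because the 2-hydroxyl is held in a hydrogen bond to the ester carbonyl and is a poor nucleophile toward the silyl chloride.

Step 4
Reactants: 6 methyl 4-(tert-butyldimethylsilyloxy)-2-hydroxy-3,5,6-trimethylbenzoate
Product: 7 methyl 2-(benzyloxy)-4-(tert-butyldimethylsilyloxy)-3,5,6-trimethylbenzoate
Conditions: BnBr, K2CO3, acetone, reflux
Reagents that add atoms: benzyl bromide, BrCc1ccccc1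
Why: Williamson ether synthesis on the remaining chelated phenol, under carbonate in dry acetone, which should benzylate it and leave in place the aryl silyl ether shielded by two ortho methyl groups.

Step 5
Reactants: 7 methyl 2-(benzyloxy)-4-(tert-butyldimethylsilyloxy)-3,5,6-trimethylbenzoate
Product: 8 methyl 2-(benzyloxy)-4-hydroxy-3,5,6-trimethylbenzoate
Conditions: n-Bu4NF, AcOH, THF, 0 °C
Reagents that add atoms: none
Why: Fluoride-induced desilylation, buffered by acetic acid so that the phenoxide is protonated at once and neither the methyl ester nor the benzyl ether is touched.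

Step 6
Reactants: 8 methyl 2-(benzyloxy)-4-hydroxy-3,5,6-trimethylbenzoate; 9 2,2,6-trimethyl-4H-1,3-dioxin-4-one
Product: 10 ArB 3-oxobutanoate (ring B aryl acetoacetate)
Conditions: xylene, 140 °C, slow addition of 9, acetone distilled off
Reagents that add atoms: none
Why: Thermal retro-[4+2] fragmentation of the dioxinone releases acetylketene, a small and very reactive acylating agent that is trapped even by di-ortho-substituted phenols (acylketene acetoacetylation), so the hindered depside C-O bond forms here without a coupling reagent.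

Step 7
Reactants: 11 methylmalonic acid
Product: 12 methylmalonyl dichloride
Conditions: SOCl2, 50 °C; distillation under reduced pressure
Reagents that add atoms: thionyl chloride, ClS(Cl)=O
Why: Acid chloride formation from a malonic acid by thionyl chloride, run at moderate temperature to avoid decarboxylation and ketene formation, with the product purified by distillation.

Step 8
Reactants: 10 ArB 3-oxobutanoate; 12 methylmalonyl dichloride
Product: 14 ArB 4-hydroxy-3,6-dimethyl-2-oxo-2H-pyran-5-carboxylate, via C-acylated acid chloride 13 (not isolated)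
Conditions: ClCH2CH2Cl, 60 °C, N2 sweep
Reagents that add atoms: none
Why: Known annulation of beta-keto esters by malonyl dichlorides, in which C-acylation of the enolised acetoacetate at its central carbon and attack of the ketone enol oxygen on the second acid chloride give the 4-hydroxy-2-pyrone-5-carboxylate, the 3-methyl group coming from the reagent.

Step 9
Reactants: 14 ArB 4-hydroxy-3,6-dimethyl-2-oxo-2H-pyran-5-carboxylate
Product: 15 ArB 4-methoxy-3,6-dimethyl-2-oxo-2H-pyran-5-carboxylate
Conditions: Me2SO4, K2CO3, acetone, reflux
Reagents that add atoms: dimethyl sulfate, COS(=O)(=O)OC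
Why: O-Alkylation of the acidic 4-hydroxy-2-pyrone (a vinylogous acid) by dimethyl sulfate and carbonate in acetone, conditions known to favour the 4-methoxy-2-pyrone over the isomeric 2-methoxy-4-pyrone.

Step 10
Reactants: 16 dichloroacetaldehyde diethyl acetal
Product: 17 dichloroacetaldehyde dibenzyl acetal (1,1-bis(benzyloxy)-2,2-dichloroethane)
Conditions: BnOH (2.5 equiv), TsOH·H2O (cat.), 120 °C, EtOH distilled off
Reagents that add atoms: benzyl alcohol, OCc1ccccc1
Why: Acid-catalysed transacetalisation driven to completion by distilling off ethanol, the less volatile benzyl alcohol replacing both ethoxy groups.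

Step 11
Reactants: 17 dichloroacetaldehyde dibenzyl acetal
Product: 18 chloroketene dibenzyl acetal (1,1-bis(benzyloxy)-2-chloroethene)
Conditions: KOC(CH3)3, THF, 0 °C to rt; filtration through basic alumina
Reagents that add atoms: none
Why: Base-induced dehydrochlorination (E2) of an alpha,alpha-dichloro acetal is the classical entry to chloroketene acetals, and the product is kept at or below room temperature and used at once because benzyl ketene acetals hydrolyse easily and undergo benzyl-Claisen rearrangement on heating.

Step 12
Reactants: 15 ArB 4-methoxy-3,6-dimethyl-2-oxo-2H-pyran-5-carboxylate; 18 chloroketene dibenzyl acetal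
Product: 21 ArB 4-(benzyloxy)-3-chloro-6-methoxy-2,5-dimethylbenzoate (2,4'-di-O-benzyl depside), via bridged lactone 19 (not isolated), via cyclohexadiene ketal 20 (not isolated)
Conditions: 18 (5 equiv), CH2Cl2, 13 kbar, 45 °C; then toluene, iPr2NEt (0.2 equiv), 90 °C
Reagents that add atoms: none
Why: Proposed new method: the nucleophilic CHCl carbon of electron-rich acetal 18 attacks pyrone C6 (beta to the C5 aryl ester, delta to the lactone carbonyl) and the acetal carbon closes on C3 in an asynchronous inverse-electron-demand [4+2] cycloaddition that forms C5'-C6' and C3'-C4' and gives bridged lactone 19, a step of strongly negative activation volume that is therefore run under pressure at a temperature below the onset of benzyl-Claisen rearrangement of 18. On warming, 19 expels CO2 by retro-[4+2] to cyclohexadiene ketal 20, whose only ring hydrogen sits on the CHCl carbon, so base-assisted 1,2-elimination can only expel benzyl alcohol and must keep chlorine. The closest known reaction type is the Diels-Alder reaction of 2-pyrone-5-carboxylates and 2-pyrone-3-carboxylates with ketene acetals followed by loss of CO2 and alcohol to alkoxybenzoates; new here are a pyrone substituted at all four carbons, its 4-methoxy donor and a chlorinated ketene acetal. Ring A closes as a six-membered carbocycle by [4+2] annulation of the two-carbon acetal unit across C3 and C6 of the pyrone diene, with aromatisation as the driving force. The stereocentres of 19 and 20 are transient and vanish on aromatisation, so none has to be controlled. The selectivity needed is regiochemical (Cl next to the C6' methyl, oxygen next to the C3' methyl), and it is secured by the polarity match between electrophilic C6 of the C6=C5-CO2ArB unit and the nucleophilic CHCl terminus, C3 being the electron-rich alpha carbon of the vinylogous carbonate and so the natural partner of the dialkoxycarbenium centre.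

Step 13
Reactants: 21 ArB 4-(benzyloxy)-3-chloro-6-methoxy-2,5-dimethylbenzoate
Product: 22 3-hydroxy-4-(methoxycarbonyl)-2,5,6-trimethylphenyl 3-chloro-4-hydroxy-6-methoxy-2,5-dimethylbenzoate (target)
Conditions: H2 (1 atm), 10% Pd/C, EtOAc, rt
Reagents that add atoms: none
Why: Hydrogenolysis of both aryl benzyl ethers over palladium on carbon in neutral ethyl acetate, stopped after two equivalents of hydrogen are taken up and run without added base, should spare the hindered aryl chloride and both esters.

**Compound list**

1 | methyl atratate (methyl 2,4-dihydroxy-3,6-dimethylbenzoate) | COC(=O)c1c(C)cc(O)c(C)c1O | starting material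
2 | methyl 5-[chloro(methoxy)methyl]-2,4-dihydroxy-3,6-dimethylbenzoate (racemic, not isolated) | COC(=O)c1c(C)c(C(Cl)OC)c(O)c(C)c1O | intermediate
3 | methyl 5-formyl-2,4-dihydroxy-3,6-dimethylbenzoate | COC(=O)c1c(C)c(C=O)c(O)c(C)c1O | intermediate
4 | methyl 2,4-dihydroxy-5-(hydroxymethyl)-3,6-dimethylbenzoate (not isolated) | COC(=O)c1c(C)c(CO)c(O)c(C)c1O | intermediate
5 | methyl 2,4-dihydroxy-3,5,6-trimethylbenzoate | COC(=O)c1c(C)c(C)c(O)c(C)c1O | intermediate
6 | methyl 4-(tert-butyldimethylsilyloxy)-2-hydroxy-3,5,6-trimethylbenzoate | COC(=O)c1c(C)c(C)c(O[Si](C)(C)C(C)(C)C)c(C)c1O | intermediate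
7 | methyl 2-(benzyloxy)-4-(tert-butyldimethylsilyloxy)-3,5,6-trimethylbenzoate | COC(=O)c1c(C)c(C)c(O[Si](C)(C)C(C)(C)C)c(C)c1OCc1ccccc1 | intermediate
8 | methyl 2-(benzyloxy)-4-hydroxy-3,5,6-trimethylbenzoate | COC(=O)c1c(C)c(C)c(O)c(C)c1OCc1ccccc1 | intermediate
9 | 2,2,6-trimethyl-4H-1,3-dioxin-4-one | CC1=CC(=O)OC(C)(C)O1 | starting material
10 | 3-(benzyloxy)-4-(methoxycarbonyl)-2,5,6-trimethylphenyl 3-oxobutanoate | CC(=O)CC(=O)Oc1c(C)c(C)c(C(=O)OC)c(OCc2ccccc2)c1C | intermediate
11 | methylmalonic acid | CC(C(=O)O)C(=O)O | starting material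
12 | methylmalonyl dichloride | CC(C(=O)Cl)C(=O)Cl | intermediate
13 | 3-(benzyloxy)-4-(methoxycarbonyl)-2,5,6-trimethylphenyl 2-acetyl-5-chloro-4-methyl-3,5-dioxopentanoate (mixture of stereoisomers, not isolated) | CC(=O)C(C(=O)C(C)C(=O)Cl)C(=O)Oc1c(C)c(C)c(C(=O)OC)c(OCc2ccccc2)c1C | intermediate
14 | 3-(benzyloxy)-4-(methoxycarbonyl)-2,5,6-trimethylphenyl 4-hydroxy-3,6-dimethyl-2-oxo-2H-pyran-5-carboxylate | Cc1oc(=O)c(C)c(O)c1C(=O)Oc1c(C)c(C)c(C(=O)OC)c(OCc2ccccc2)c1C | intermediate
15 | 3-(benzyloxy)-4-(methoxycarbonyl)-2,5,6-trimethylphenyl 4-methoxy-3,6-dimethyl-2-oxo-2H-pyran-5-carboxylate | Cc1oc(=O)c(C)c(OC)c1C(=O)Oc1c(C)c(C)c(C(=O)OC)c(OCc2ccccc2)c1C | intermediate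
16 | dichloroacetaldehyde diethyl acetal | CCOC(OCC)C(Cl)Cl | starting material
17 | dichloroacetaldehyde dibenzyl acetal (1,1-bis(benzyloxy)-2,2-dichloroethane) | ClC(Cl)C(OCc1ccccc1)OCc1ccccc1 | intermediate
18 | chloroketene dibenzyl acetal (1,1-bis(benzyloxy)-2-chloroethene) | ClC=C(OCc1ccccc1)OCc1ccccc1 | intermediate
19 | 3-(benzyloxy)-4-(methoxycarbonyl)-2,5,6-trimethylphenyl 8,8-bis(benzyloxy)-7-chloro-5-methoxy-1,4-dimethyl-3-oxo-2-oxabicyclo[2.2.2]oct-5-ene-6-carboxylate (racemic mixture of CHCl epimers, not isolated) | CC12OC(=O)C(C)(C(OC)=C1C(=O)Oc1c(C)c(C)c(C(=O)OC)c(OCc3ccccc3)c1C)C(OCc1ccccc1)(OCc1ccccc1)C2Cl | intermediate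
20 | 3-(benzyloxy)-4-(methoxycarbonyl)-2,5,6-trimethylphenyl 4,4-bis(benzyloxy)-3-chloro-6-methoxy-2,5-dimethylcyclohexa-1,5-diene-1-carboxylate (racemic, not isolated) | CC1=C(C(=O)Oc2c(C)c(C)c(C(=O)OC)c(OCc3ccccc3)c2C)C(OC)=C(C)C(OCc2ccccc2)(OCc2ccccc2)C1Cl | intermediate
21 | 3-(benzyloxy)-4-(methoxycarbonyl)-2,5,6-trimethylphenyl 4-(benzyloxy)-3-chloro-6-methoxy-2,5-dimethylbenzoate | COC(=O)c1c(C)c(C)c(OC(=O)c2c(C)c(Cl)c(OCc3ccccc3)c(C)c2OC)c(C)c1OCc1ccccc1 | intermediate
22 | 3-hydroxy-4-(methoxycarbonyl)-2,5,6-trimethylphenyl 3-chloro-4-hydroxy-6-methoxy-2,5-dimethylbenzoate | COC(=O)c1c(C)c(C)c(OC(=O)c2c(C)c(Cl)c(O)c(C)c2OC)c(C)c1O | target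

**Step count and risks**

Total step count: 13. Longest linear sequence: 10 steps (steps 1 to 6, 8, 9, 12 and 13, from methyl atratate 1).

Steps most likely to fail:

1. Step 12 (the step marked as a proposed new method). The cycloaddition may be too slow at the fully substituted, donor-bearing diene, so that the acetal is consumed by hydrolysis, oligomerisation or benzyl-Claisen rearrangement before ring A forms. The fallback uses known chemistry: it gives up the pyrone-to-arene conversion and builds ring A from aromatic material, because ring A is a 5-chloro-2-O-methyl atratate unit. It sets out from 1 and 8 and returns to the route at 21. Chlorination of 1 by SO2Cl2 in Et2O at 0 °C at the only free ring position should give methyl 3-chloro-4,6-dihydroxy-2,5-dimethylbenzoate F1. Benzylation of the non-chelated hydroxyl (BnBr, K2CO3, acetone, rt) should give methyl 4-(benzyloxy)-3-chloro-6-hydroxy-2,5-dimethylbenzoate F2. Methylation of the chelated hydroxyl (MeI, K2CO3, DMF, 60 °C) should give methyl 4-(benzyloxy)-3-chloro-6-methoxy-2,5-dimethylbenzoate F3. Saponification of the hindered ester (KOH, aqueous DMSO, 90 °C) should give 4-(benzyloxy)-3-chloro-6-methoxy-2,5-dimethylbenzoic acid F4. Trifluoroacetic anhydride in toluene at rt should convert F4 into 4-(benzyloxy)-3-chloro-6-methoxy-2,5-dimethylbenzoic trifluoroacetic anhydride F5, which acylates phenol 8 through its acylium ion to give 21.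

2. Step 8. O-acylation and oligomerisation through chlorocarbonyl(methyl)ketene, or HCl-promoted loss of the aryl acetoacetate, may outrun the C-acylation and ring closure. The fallback separates the two bond formations and sets out from 10, returning at 14. C-Acylation of the magnesium enolate of 10 (MgCl2, pyridine, CH2Cl2, 0 °C) by the half-ester acid chloride ethyl 3-chloro-2-methyl-3-oxopropanoate should give 1-ArB 5-ethyl 2-acetyl-4-methyl-3-oxopentanedioate F6. DBU in toluene at 80 °C should then close the lactone from the acetyl enol oxygen onto the ethyl ester, with loss of ethanol, to give 14.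

3. Step 13. Hydrodechlorination at C5' may compete with O-debenzylation on the palladium surface. The fallback replaces reduction by Lewis-acid ether cleavage and sets out from 21, returning at 22. BCl3 and pentamethylbenzene as cation scavenger in CH2Cl2 at -78 °C should remove both benzyl groups as benzylpentamethylbenzene, leaving the aryl chloride, the aryl methyl ether and both esters untouched at this temperature. No new compound lies on this path.

**Further compounds**

F1 | step 12 | methyl 3-chloro-4,6-dihydroxy-2,5-dimethylbenzoate | COC(=O)c1c(C)c(Cl)c(O)c(C)c1O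
F2 | step 12 | methyl 4-(benzyloxy)-3-chloro-6-hydroxy-2,5-dimethylbenzoate | COC(=O)c1c(C)c(Cl)c(OCc2ccccc2)c(C)c1O
F3 | step 12 | methyl 4-(benzyloxy)-3-chloro-6-methoxy-2,5-dimethylbenzoate | COC(=O)c1c(C)c(Cl)c(OCc2ccccc2)c(C)c1OC
F4 | step 12 | 4-(benzyloxy)-3-chloro-6-methoxy-2,5-dimethylbenzoic acid | OC(=O)c1c(C)c(Cl)c(OCc2ccccc2)c(C)c1OC
F5 | step 12 | 4-(benzyloxy)-3-chloro-6-methoxy-2,5-dimethylbenzoic trifluoroacetic anhydride | O=C(OC(=O)C(F)(F)F)c1c(C)c(Cl)c(OCc2ccccc2)c(C)c1OC
F6 | step 8 | 1-[3-(benzyloxy)-4-(methoxycarbonyl)-2,5,6-trimethylphenyl] 5-ethyl 2-acetyl-4-methyl-3-oxopentanedioate | CCOC(=O)C(C)C(=O)C(C(C)=O)C(=O)Oc1c(C)c(C)c(C(=O)OC)c(OCc2ccccc2)c1C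
F0 | step 13 | none | none
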